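**Leftover nucleophile.** The flask ends with nucleophile left over, and I ask how much of that leftover can still react.

| flask | electrophile | nucleophile | free base | remark | time |
|---|---|---|---|---|---|
| dusk | 0.050 M | 1.7 equiv | 0.30 equiv (fed, over 1.5 h) | run made earlier; the fed solution adds 0.20 times the starting volume |  |
| noon | 0.050 M | 3.8 equiv | 0.30 equiv (fed, over 1.5 h) | run made earlier; the fed solution adds 0.20 times the starting volume |  |
| dawn | 0.10 M | 2.5 equiv | 0.30 equiv (fed, over 1.5 h) | run made earlier; the fed solution adds 0.20 times the starting volume |  |
| flask | 0.050 M | 2.50 equiv | 0.300 equiv (fed, over 1.5 h) | the fed solution adds 0.20 times the starting volume | 10 d |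

| run | time / d | electrophile / % | product / % |
|---|---|---|---|
| dusk | 0.333 | 83.1 | 10.1 |
| dusk | 0.833 | 66.9 | 22.7 |
| dusk | 1.67 | 50.4 | 34.8 |
| dusk | 2.50 | 41.3 | 43.2 |
| dusk | 4.00 | 31.8 | 53.0 |
| dusk | 5.00 | 28.6 | 56.9 |
| dusk | 6.00 | 25.2 | 60.6 |
| noon | 0.500 | 57.3 | 30.1 |
| noon | 0.833 | 43.5 | 42.5 |
| noon | 1.04 | 37.8 | 47.7 |
| noon | 1.67 | 26.1 | 59.4 |
| noon | 2.50 | 17.8 | 70.4 |
| noon | 4.00 | 11.1 | 81.0 |
| noon | 6.00 | 6.4 | 87.9 |
| dawn | 1.25 | 25.2 | 53.0 |
| dawn | 2.50 | 16.2 | 68.9 |
| dawn | 4.00 | 11.4 | 78.3 |
| dawn | 5.00 | 9.8 | 82.5 |
| dawn | 6.00 | 7.4 | 85.6 |

(standard deviation of a reading: 0.5 percentage points)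

- percentages count the electrophile that a species holds: one idle adduct counts as two
- product is meant together with its idle adduct and crystals
- every charge counts on the volume at the start, and the solution that is fed holds the whole dose
- solid, in amounts per volume of the solution: crystals
- the numbers in the tables scatter with a standard deviation of 0.5 percentage points
- reactions considered so far: crystals <-> product; nucleophile + acid set free <-> protonated nucleophile; electrophile + nucleophile -> acid set free + product; acid set free + free base <-> salt of the base; electrophile + product <-> idle adduct
- in an amount of product, one idle adduct counts as one product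
- what has gone from electrophile into another species counts as reacted, even if it can come back
- the earlier runs do not show how much of nucleophile is bound; that part of a forecast is a guess

* part of the electrophile that has reacted at 10 d
* share of the unused nucleophile that is free and not bound as protonated nucleophile, at 10 d

**Same clock.** The product step joins two molecules. So with the equivalents held, I let the clock run on charge times time. The dawn run has twice the flask's charge and the same equivalents of nucleophile, so its reading at 5.00 d stands in for the flask at 10 d. In that dawn reading 90.2 % has reacted and product stands at 0.825 of the charge.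

**The toll.** Each product takes one nucleophile and sets one acid free, and that acid can bind a second nucleophile. I call the nucleophile lost from the free pool per product the toll, an effective stoichiometry, and take it as 2.00. In the flask, free nucleophile is then 0.850 of the electrophile charge. Unused nucleophile is 1.67, so the free share is 50.7 %.

**Weak link.** The runs do not show how much nucleophile is bound, so the toll is a guess. The doubt is the free base. Crediting it with 0.300 equiv of the acid gives a share of 68.7 %. I commit to the lower figure: 90.2 % reacted and 50.7 % free.

**Result.** The forecast, higher than mine on the share, says 91 % and 68 %, holding that “each acid beyond the 0.30 equiv of base takes one nucleophile”. The flask gives 91.5 % reacted and 50.5 % free.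

    crystals ⇌ product, rate k1*(cs1 - [product]) while solid is left; crystals form when [product] > cs1 (solubility = 29.0 mM, k = 0.550 h⁻¹)
    nucleophile + acid set free ⇌ protonated nucleophile, settled at all times (K = 2700 M⁻¹)
    electrophile + nucleophile → acid set free + product (k = 0.230 M⁻¹ h⁻¹)
    acid set free + free base ⇌ salt of the base (K = 99.0 M⁻¹, k = 14.0 M⁻¹ h⁻¹)
    electrophile + product ⇌ idle adduct, settled at all times (K = 30.0 M⁻¹)

**Where acid went.** With 84.1 % product and 33 % of the nucleophile unbound in the flask, the toll reads 1.98, and protonated nucleophile stands far above the salt of the base. That binding is a part of why the flask stands at 91.5 % reacted: without it, both ways, the flask reaches 95.8 %. The main reason is the hour of the reading: ten times later, >99.9 % has reacted.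

**Next flask.** The neighbour with 1.50 equiv of nucleophile ends with 63.5 % product, so a toll of 2.00 gives a share of 26.6 %. Its computed share is 31.4 %.

The runs come from a simulation for substances that don't exist.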